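**Retrosynthetic overview**
- The target comes from allylic oxidation of C15 in the corresponding isopropenyl lactone. That lactone comes from a cyclohexane triol acrylate by acetylation of O-8 and O-14, then lactonisation of O-6 onto C12. The triol comes from a bridged bicyclic keto ester in which C7 is a ketone and C10 carries only an ester.
- Key disconnection of the keto ester: C8–C9 and C5–C6, a [3+3] α,α'-annulation. One partner is a chiral enamine of dihydroxyacetone acetonide (C6–C7–C8). The other is the Morita–Baylis–Hillman acetate of methyl acrylate and methacrolein (C9–C10–C5 with C1, C3, C4, C15).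
- Enabling feature: O-6 and O-8 are cis-1,3 across C7. Tied as an acetonide (temporary 1,3-dioxane ring) on a C7 ketone, C6 and C8 become the two enamine carbons of one ring. The exocyclic ester-level carbon on C10 (future C1) makes C9=C10 an acrylate and C5 an allylic acetate.
- Ring order: dioxane (present from the start, temporary), then cyclohexane C5–C10 (step 4), dioxane removed (step 12), γ-lactone last (step 14).

Key step: step 4

Remark: positions use elemane numbering (C10 quaternary carbon, C9 ring CH2, C8 acetoxy carbon, C7, C6 lactone carbinol carbon, C5; C1=C2 vinyl; C3=C4–C15 acrolein; C11(=C13)–C12 lactone; C14 acetoxymethyl). α is the ring face of O-6, O-8 and the vinyl group; β is the face of C4, C11 and C14. Compound 15 is expected as an E/Z mixture and 17/18 as C11 epimers, both without consequence.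

**Step 1**
Reactants: 1 methyl acrylate; 2 methacrolein
Product: 3 methyl 3-hydroxy-4-methyl-2-methylidenepent-4-enoate (racemic)
Conditions: DABCO (0.3 equiv), neat, rt
Reagents that add atoms: none
Why: Morita–Baylis–Hillman reaction, in which the ammonium enolate of the acrylate adds to the aldehyde carbon of methacrolein (which has no α-hydrogen and cannot act as donor); the carbinol centre is racemic and is erased in step 4.

**Step 2**
Reactants: 3 methyl 3-hydroxy-4-methyl-2-methylidenepent-4-enoate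
Product: 4 methyl 3-acetoxy-4-methyl-2-methylidenepent-4-enoate (racemic)
Conditions: Ac2O, pyridine, DMAP (cat.), CH2Cl2, 0 °C
Reagents that add atoms: acetic anhydride CC(=O)OC(C)=O
Why: DMAP-catalysed O-acetylation installs the leaving group for the SN2' event of step 4.

**Step 3**
Reactants: 5 2,2-dimethyl-1,3-dioxan-5-one; 6 (2R,5R)-2,5-dimethylpyrrolidine
Product: 7 (2R,5R)-1-(2,2-dimethyl-4H-1,3-dioxin-5-yl)-2,5-dimethylpyrrolidine
Conditions: 4 Å molecular sieves, cyclohexane, 60 °C
Reagents that add atoms: none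
Why: Enamine condensation of a symmetrical ketone; the C2-symmetric amine makes both N–C rotamers identical, so one defined chiral enamine results.

**Step 4**
Reactants: 7 (2R,5R)-1-(2,2-dimethyl-4H-1,3-dioxin-5-yl)-2,5-dimethylpyrrolidine; 4 methyl 3-acetoxy-4-methyl-2-methylidenepent-4-enoate
Product: 10 methyl 3,3-dimethyl-9-oxo-6-(prop-1-en-2-yl)-2,4-dioxabicyclo[3.3.1]nonane-7-carboxylate (O-6 and O-8 α and bridged; 5β-isopropenyl; 10α-CO2Me), via C8-alkylated enamine 8 (not isolated), via bicyclic iminium acetate 9 (not isolated)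
Conditions: MeCN, 0 °C → 60 °C; then AcOH–NaOAc–H2O, rt
Reagents that add atoms: water O
Why: The enamine carbon adds to the terminal CH2 of the 2-(1-acetoxyalkyl)acrylate and acetate is lost by E1cB (overall SN2'), which forms C8–C9 and leaves an (E)-dienoate; acetate then moves the iminium to the enamine on the C6 side, whose intramolecular Michael addition to C5 forms C5–C6 and gives iminium 9, hydrolysed on work-up. The closest known reaction type is the α,α'-annulation of cyclic-ketone enamines with 2-(halomethyl)- and 2-(acyloxyalkyl)acrylates to bicyclo[3.3.1]nonan-9-ones. The cyclohexane closes by a 6-endo-trig conjugate addition with the enamine double bond inside the forming ring; the dioxane ring is already present. C8 is set by the auxiliary, whose methyl group next to the reacting enamine carbon shields one face (steric model; the sense is a prediction); C6 follows C8 because the tether can only reach the same face of the dioxene ring; C5 follows from a chair transition state in which the isopropenyl group, cis to C9 on the (E)-alkene, becomes axial and so trans to O-6; C10 is protonated last and is erased in step 5. The step needs attack at the CH2 terminus instead of the acetate carbon and 1,4- instead of 1,6-addition to the dienoate; acrylate polarisation secures the first and ring size (six against eight) the second.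

**Step 5**
Reactants: 10 methyl 3,3-dimethyl-9-oxo-6-(prop-1-en-2-yl)-2,4-dioxabicyclo[3.3.1]nonane-7-carboxylate
Product: 11 methyl 3,3-dimethyl-9-oxo-6-(prop-1-en-2-yl)-7-{[(triisopropylsilyl)oxy]methyl}-2,4-dioxabicyclo[3.3.1]nonane-7-carboxylate (10α-CO2Me, 10β-CH2OSi)
Conditions: LiN(i-Pr)2, THF, −78 °C; then i-Pr3SiOCH2Cl, −78 → −30 °C
Reagents that add atoms: (triisopropylsiloxy)methyl chloride CC(C)[Si](OCCl)(C(C)C)C(C)C
Why: C-alkoxymethylation of the ester enolate, the only enolisable site because the hydrogens beside the ketone are bridgehead hydrogens; the electrophile should enter C10 from the β face, away from the O–CMe2–O bridge that caps the α face, which sets the quaternary centre with C14 β and the ester (future vinyl) α.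

**Step 6**
Reactants: 11 methyl 3,3-dimethyl-9-oxo-6-(prop-1-en-2-yl)-7-{[(triisopropylsilyl)oxy]methyl}-2,4-dioxabicyclo[3.3.1]nonane-7-carboxylate
Product: 12 9-hydroxy-3,3-dimethyl-6-(prop-1-en-2-yl)-7-{[(triisopropylsilyl)oxy]methyl}-2,4-dioxabicyclo[3.3.1]nonane-7-carbaldehyde (7β-OH)
Conditions: i-Bu2AlH (3 equiv), CH2Cl2, −78 °C; aq. potassium sodium tartrate
Reagents that add atoms: none
Why: Partial hydride reduction of the α-quaternary, β-silyloxy ester stops at the aluminium hemiacetal and gives the aldehyde on work-up; the ketone is reduced as well (hydride from the open α face), which is harmless because step 8 restores it.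

**Step 7**
Reactants: 12 9-hydroxy-3,3-dimethyl-6-(prop-1-en-2-yl)-7-{[(triisopropylsilyl)oxy]methyl}-2,4-dioxabicyclo[3.3.1]nonane-7-carbaldehyde
Product: 13 7-ethenyl-3,3-dimethyl-6-(prop-1-en-2-yl)-7-{[(triisopropylsilyl)oxy]methyl}-2,4-dioxabicyclo[3.3.1]nonan-9-ol
Conditions: Ph3PCH3Br, KOt-Bu, THF, 0 °C → rt
Reagents that add atoms: methyltriphenylphosphonium bromide (as its ylide) C[P+](c1ccccc1)(c1ccccc1)c1ccccc1.[Br-]
Why: Wittig methylenation of the non-enolisable aldehyde gives the C1=C2 vinyl group without touching the C10 centre.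

**Step 8**
Reactants: 13 7-ethenyl-3,3-dimethyl-6-(prop-1-en-2-yl)-7-{[(triisopropylsilyl)oxy]methyl}-2,4-dioxabicyclo[3.3.1]nonan-9-ol
Product: 14 7-ethenyl-3,3-dimethyl-6-(prop-1-en-2-yl)-7-{[(triisopropylsilyl)oxy]methyl}-2,4-dioxabicyclo[3.3.1]nonan-9-one
Conditions: Dess–Martin periodinane, CH2Cl2, rt
Reagents that add atoms: none
Why: Dess–Martin oxidation of the only free alcohol returns the C7 ketone under neutral conditions.

**Step 9**
Reactants: 14 7-ethenyl-3,3-dimethyl-6-(prop-1-en-2-yl)-7-{[(triisopropylsilyl)oxy]methyl}-2,4-dioxabicyclo[3.3.1]nonan-9-one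
Product: 15 tert-butyl 2-[7-ethenyl-3,3-dimethyl-6-(prop-1-en-2-yl)-7-{[(triisopropylsilyl)oxy]methyl}-2,4-dioxabicyclo[3.3.1]nonan-9-ylidene]acetate
Conditions: (EtO)2P(O)CH2CO2t-Bu, NaH, THF, 0 → 65 °C
Reagents that add atoms: tert-butyl diethylphosphonoacetate CCOP(=O)(CC(=O)OC(C)(C)C)OCC
Why: Horner–Wadsworth–Emmons olefination of a non-enolisable ketone activated by two α-oxygens attaches C11 and C12; the alkene geometry is lost in step 10.

**Step 10**
Reactants: 15 tert-butyl 2-[7-ethenyl-3,3-dimethyl-6-(prop-1-en-2-yl)-7-{[(triisopropylsilyl)oxy]methyl}-2,4-dioxabicyclo[3.3.1]nonan-9-ylidene]acetate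
Product: 16 tert-butyl 2-[7-ethenyl-3,3-dimethyl-6-(prop-1-en-2-yl)-7-{[(triisopropylsilyl)oxy]methyl}-2,4-dioxabicyclo[3.3.1]nonan-9-yl]acetate (7α-H, side chain β)
Conditions: Cu(OAc)2 (5 mol %), 1,2-bis(diphenylphosphino)benzene (5 mol %), (EtO)2MeSiH, t-BuOH, toluene, rt
Reagents that add atoms: none
Why: Copper hydride conjugate reduction is selective for the enoate over the isolated alkenes; hydride should reach C7 from the α face because the β face is covered by the carbocycle bridge with its 5β-isopropenyl and 10β-silyloxymethyl groups, which sets C7.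

**Step 11**
Reactants: 16 tert-butyl 2-[7-ethenyl-3,3-dimethyl-6-(prop-1-en-2-yl)-7-{[(triisopropylsilyl)oxy]methyl}-2,4-dioxabicyclo[3.3.1]nonan-9-yl]acetate
Product: 19 tert-butyl 2-[7-ethenyl-3,3-dimethyl-6-(prop-1-en-2-yl)-7-{[(triisopropylsilyl)oxy]methyl}-2,4-dioxabicyclo[3.3.1]nonan-9-yl]prop-2-enoate, via Mannich base 17 (not isolated), via trimethylammonium iodide 18 (not isolated)
Conditions: LiN(i-Pr)2, THF, −78 °C; [Me2N=CH2]I, −78 → 0 °C; then MeI, MeOH, rt; then aq. NaHCO3, CH2Cl2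
Reagents that add atoms: N,N-dimethylmethyleneiminium iodide C=[N+](C)C.[I-]
Why: Ester-enolate Mannich reaction, N-quaternisation and E1cB elimination (α-methylenation) install C13; C11 is the only acidic position.

**Step 12**
Reactants: 19 tert-butyl 2-[7-ethenyl-3,3-dimethyl-6-(prop-1-en-2-yl)-7-{[(triisopropylsilyl)oxy]methyl}-2,4-dioxabicyclo[3.3.1]nonan-9-yl]prop-2-enoate
Product: 20 tert-butyl 2-[4-ethenyl-2,6-dihydroxy-4-(hydroxymethyl)-3-(prop-1-en-2-yl)cyclohexyl]prop-2-enoate (6α-OH, 8α-OH, 14-OH)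
Conditions: aq. HF (48%), MeCN, 0 °C → rt
Reagents that add atoms: none
Why: Acetal hydrolysis and Si–O cleavage free the three hydroxyls and let the ring flip to the all-equatorial chair; the tert-butyl acrylate is inert here, so no lactone forms yet.

**Step 13**
Reactants: 20 tert-butyl 2-[4-ethenyl-2,6-dihydroxy-4-(hydroxymethyl)-3-(prop-1-en-2-yl)cyclohexyl]prop-2-enoate
Product: 21 tert-butyl 2-[6-acetoxy-4-(acetoxymethyl)-4-ethenyl-2-hydroxy-3-(prop-1-en-2-yl)cyclohexyl]prop-2-enoate (8α-OAc, 14-OAc, 6α-OH free)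
Conditions: Ac2O (2.1 equiv), pyridine, CH2Cl2, −20 °C
Reagents that add atoms: acetic anhydride CC(=O)OC(C)=O
Why: Sterically controlled acylation should take the primary O-14 and the secondary O-8 (one branched neighbour) before O-6 (branched neighbours on both sides).

**Step 14**
Reactants: 21 tert-butyl 2-[6-acetoxy-4-(acetoxymethyl)-4-ethenyl-2-hydroxy-3-(prop-1-en-2-yl)cyclohexyl]prop-2-enoate
Product: 22 8α,14-diacetoxyelema-1,3,11(13)-trien-6α,12-olide (the target with isopropenyl in place of the acrolein unit)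
Conditions: CF3CO2H–CH2Cl2 (1:9), 0 °C → rt
Reagents that add atoms: none
Why: Acidolysis of the tert-butyl ester and 5-exo-trig lactonisation by the only free hydroxyl (O-6) give the trans-fused α-methylene-γ-butyrolactone; no stereocentre is touched.

**Step 15**
Reactants: 22 8α,14-diacetoxyelema-1,3,11(13)-trien-6α,12-olide
Product: 23 target, 8α,14-diacetoxy-15-oxoelema-1,3,11(13)-trien-6α,12-olide
Conditions: SeO2, 1,4-dioxane, 80 °C
Reagents that add atoms: selenium dioxide O=[Se]=O
Why: Selenium dioxide allylic oxidation (ene reaction, then [2,3] shift) converts the methyl group of the electron-rich 1,1-disubstituted alkene into the enal; the vinyl group has no allylic hydrogen and the lactone methylene is electron-poor.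

**Compound list**
1 | methyl acrylate | C=CC(=O)OC | starting material
2 | methacrolein | CC(=C)C=O | starting material
3 | methyl 3-hydroxy-4-methyl-2-methylidenepent-4-enoate (racemic) | C=C(C(=O)OC)C(O)C(C)=C | intermediate
4 | methyl 3-acetoxy-4-methyl-2-methylidenepent-4-enoate (racemic) | C=C(C(=O)OC)C(OC(C)=O)C(C)=C | intermediate
5 | 2,2-dimethyl-1,3-dioxan-5-one | CC1(C)OCC(=O)CO1 | starting material
6 | (2R,5R)-2,5-dimethylpyrrolidine | C[C@@H]1CC[C@@H](C)N1 | starting material
7 | (2R,5R)-1-(2,2-dimethyl-4H-1,3-dioxin-5-yl)-2,5-dimethylpyrrolidine | C[C@@H]1CC[C@@H](C)N1C1=COC(C)(C)OC1 | intermediate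
8 | C8-alkylated enamine: methyl (2E)-2-{[2,2-dimethyl-5-((2R,5R)-2,5-dimethylpyrrolidin-1-yl)-4H-1,3-dioxin-4-yl]methyl}-4-methylpenta-2,4-dienoate | COC(=O)/C(C[C@@H]1OC(C)(C)OC=C1N1[C@H](C)CC[C@H]1C)=C/C(C)=C | intermediate
9 | bicyclic iminium acetate: (2R,5R)-1-[7-(methoxycarbonyl)-3,3-dimethyl-6-(prop-1-en-2-yl)-2,4-dioxabicyclo[3.3.1]nonan-9-ylidene]-2,5-dimethylpyrrolidinium acetate | COC(=O)[C@@H]1C[C@H](OC(C)(C)O3)C(=[N+]4[C@H](C)CC[C@H]4C)[C@H]3[C@H]1C(C)=C.CC(=O)[O-] | intermediate
10 | methyl 3,3-dimethyl-9-oxo-6-(prop-1-en-2-yl)-2,4-dioxabicyclo[3.3.1]nonane-7-carboxylate (isopropenyl anti, ester syn to the O–CMe2–O bridge) | COC(=O)[C@@H]1C[C@H](OC(C)(C)O3)C(=O)[C@H]3[C@H]1C(C)=C | intermediate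
11 | methyl 3,3-dimethyl-9-oxo-6-(prop-1-en-2-yl)-7-{[(triisopropylsilyl)oxy]methyl}-2,4-dioxabicyclo[3.3.1]nonane-7-carboxylate (silyloxymethyl anti to the bridge) | COC(=O)[C@]1(CO[Si](C(C)C)(C(C)C)C(C)C)C[C@H](OC(C)(C)O3)C(=O)[C@H]3[C@H]1C(C)=C | intermediate
12 | 9-hydroxy-3,3-dimethyl-6-(prop-1-en-2-yl)-7-{[(triisopropylsilyl)oxy]methyl}-2,4-dioxabicyclo[3.3.1]nonane-7-carbaldehyde | O=C[C@]1(CO[Si](C(C)C)(C(C)C)C(C)C)C[C@H](OC(C)(C)O3)[C@@H](O)[C@H]3[C@H]1C(C)=C | intermediate
13 | 7-ethenyl-3,3-dimethyl-6-(prop-1-en-2-yl)-7-{[(triisopropylsilyl)oxy]methyl}-2,4-dioxabicyclo[3.3.1]nonan-9-ol | C=C[C@]1(CO[Si](C(C)C)(C(C)C)C(C)C)C[C@H](OC(C)(C)O3)[C@@H](O)[C@H]3[C@H]1C(C)=C | intermediate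
14 | 7-ethenyl-3,3-dimethyl-6-(prop-1-en-2-yl)-7-{[(triisopropylsilyl)oxy]methyl}-2,4-dioxabicyclo[3.3.1]nonan-9-one | C=C[C@]1(CO[Si](C(C)C)(C(C)C)C(C)C)C[C@H](OC(C)(C)O3)C(=O)[C@H]3[C@H]1C(C)=C | intermediate
15 | tert-butyl 2-[7-ethenyl-3,3-dimethyl-6-(prop-1-en-2-yl)-7-{[(triisopropylsilyl)oxy]methyl}-2,4-dioxabicyclo[3.3.1]nonan-9-ylidene]acetate (E/Z mixture) | C=C[C@]1(CO[Si](C(C)C)(C(C)C)C(C)C)C[C@H](OC(C)(C)O3)C(=CC(=O)OC(C)(C)C)[C@H]3[C@H]1C(C)=C | intermediate
16 | tert-butyl 2-[7-ethenyl-3,3-dimethyl-6-(prop-1-en-2-yl)-7-{[(triisopropylsilyl)oxy]methyl}-2,4-dioxabicyclo[3.3.1]nonan-9-yl]acetate (7α-H) | C=C[C@]1(CO[Si](C(C)C)(C(C)C)C(C)C)C[C@H](OC(C)(C)O3)[C@@H](CC(=O)OC(C)(C)C)[C@H]3[C@H]1C(C)=C | intermediate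
17 | Mannich base: tert-butyl 3-(dimethylamino)-2-[bicyclic-9-yl]propanoate (C11 epimers) | C=C[C@]1(CO[Si](C(C)C)(C(C)C)C(C)C)C[C@H](OC(C)(C)O3)[C@@H](C(CN(C)C)C(=O)OC(C)(C)C)[C@H]3[C@H]1C(C)=C | intermediate
18 | trimethylammonium iodide of 17 (C11 epimers) | C=C[C@]1(CO[Si](C(C)C)(C(C)C)C(C)C)C[C@H](OC(C)(C)O3)[C@@H](C(C[N+](C)(C)C)C(=O)OC(C)(C)C)[C@H]3[C@H]1C(C)=C.[I-] | intermediate
19 | tert-butyl 2-[7-ethenyl-3,3-dimethyl-6-(prop-1-en-2-yl)-7-{[(triisopropylsilyl)oxy]methyl}-2,4-dioxabicyclo[3.3.1]nonan-9-yl]prop-2-enoate | C=C[C@]1(CO[Si](C(C)C)(C(C)C)C(C)C)C[C@H](OC(C)(C)O3)[C@@H](C(=C)C(=O)OC(C)(C)C)[C@H]3[C@H]1C(C)=C | intermediate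
20 | tert-butyl 2-[4-ethenyl-2,6-dihydroxy-4-(hydroxymethyl)-3-(prop-1-en-2-yl)cyclohexyl]prop-2-enoate (all ring substituents of C5–C8 equatorial) | C=C[C@]1(CO)C[C@H](O)[C@@H](C(=C)C(=O)OC(C)(C)C)[C@H](O)[C@H]1C(C)=C | intermediate
21 | tert-butyl 2-[6-acetoxy-4-(acetoxymethyl)-4-ethenyl-2-hydroxy-3-(prop-1-en-2-yl)cyclohexyl]prop-2-enoate | C=C[C@]1(COC(C)=O)C[C@H](OC(C)=O)[C@@H](C(=C)C(=O)OC(C)(C)C)[C@H](O)[C@H]1C(C)=C | intermediate
22 | 8α,14-diacetoxyelema-1,3,11(13)-trien-6α,12-olide | C=C[C@]1(COC(C)=O)C[C@H](OC(C)=O)[C@H]2C(=C)C(=O)O[C@@H]2[C@H]1C(C)=C | intermediate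
23 | 8α,14-diacetoxy-15-oxoelema-1,3,11(13)-trien-6α,12-olide | C=C[C@]1(COC(C)=O)C[C@H](OC(C)=O)[C@H]2C(=C)C(=O)O[C@@H]2[C@H]1C(=C)C=O | target

**Totals**
Total steps: 15. Longest linear sequence: 14 steps (1, 2, 4–15); step 3 is a one-step side branch.

**Steps most likely to fail**

Step 4. What may go wrong: poor enantiofacial control by the auxiliary in the first C–C bond formation, and erosion of it because the second, tether-enforced closure runs against the auxiliary's preferred face. The fallback sets out from 5 and 3 and returns at 10. Compound 5 is condensed with (S)-1-amino-2-(methoxymethyl)pyrrolidine to the hydrazone F1. Compound 3 is converted (NBS, Me2S) into the rearranged allylic bromide methyl (2Z)-2-(bromomethyl)-4-methylpenta-2,4-dienoate F2. The azaenolate of F1 (t-BuLi, THF, −78 °C) is alkylated with F2 to the alkylated hydrazone F3; by the facial rule established for alkylations of such hydrazone azaenolates, this gives the C8 configuration of the target. Aqueous oxalic acid removes the auxiliary to give the 4-substituted dioxanone F4. Pyrrolidine in MeCN then closes the ring by the same intramolecular enamine Michael addition, and hydrolysis gives 10.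

Step 5. What may go wrong: the electrophile enters C10 from the α face (syn to the acetonide) because the axial 5β-isopropenyl group hinders the β face. The fallback inverts the order in which the two C10 substituents are introduced; it sets out from 10 and returns at 13. The enolate of 10 is added to acetaldehyde to give the aldol adduct F5 (hydroxyethyl α, ester β). Burgess dehydration gives the vinyl ester F6. LiAlH4 reduces ester and ketone to the diol F7. Selective silylation of the primary hydroxyl (i-Pr3SiCl, imidazole) gives 13.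

Step 13. What may go wrong: insufficient discrimination between O-8 and O-6 in the acylation, which would later give the isomeric 8,12-lactone. The fallback sets out from 20 and returns at 22. The bulkier t-BuMe2SiCl (imidazole, DMF, 0 °C) silylates O-14 and O-8 to the bis-silyl ether F8. CF3CO2H in CH2Cl2 closes the lactone on O-6 to give the bis-silyl lactone F9. HF·pyridine gives the diol lactone F10, and Ac2O, pyridine and DMAP acetylate both hydroxyls to give 22.

**Further compounds**
F1 | step 4 | (S)-N-(2,2-dimethyl-1,3-dioxan-5-ylidene)-2-(methoxymethyl)pyrrolidin-1-amine | COC[C@@H]1CCCN1N=C1COC(C)(C)OC1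
F2 | step 4 | methyl (2Z)-2-(bromomethyl)-4-methylpenta-2,4-dienoate | COC(=O)/C(CBr)=C/C(C)=C
F3 | step 4 | C8-alkylated hydrazone of F1 carrying the dienoate side chain | COC(=O)/C(C[C@@H]1OC(C)(C)OCC1=NN1CCC[C@H]1COC)=C/C(C)=C
F4 | step 4 | methyl (2E)-2-[(2,2-dimethyl-5-oxo-1,3-dioxan-4-yl)methyl]-4-methylpenta-2,4-dienoate | COC(=O)/C(C[C@@H]1OC(C)(C)OCC1=O)=C/C(C)=C
F5 | step 5 | methyl 7-(1-hydroxyethyl)-3,3-dimethyl-9-oxo-6-(prop-1-en-2-yl)-2,4-dioxabicyclo[3.3.1]nonane-7-carboxylate (carbinol epimers) | COC(=O)[C@@]1(C(C)O)C[C@H](OC(C)(C)O3)C(=O)[C@H]3[C@H]1C(C)=C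
F6 | step 5 | methyl 7-ethenyl-3,3-dimethyl-9-oxo-6-(prop-1-en-2-yl)-2,4-dioxabicyclo[3.3.1]nonane-7-carboxylate | COC(=O)[C@@]1(C=C)C[C@H](OC(C)(C)O3)C(=O)[C@H]3[C@H]1C(C)=C
F7 | step 5 | 7-ethenyl-7-(hydroxymethyl)-3,3-dimethyl-6-(prop-1-en-2-yl)-2,4-dioxabicyclo[3.3.1]nonan-9-ol | C=C[C@]1(CO)C[C@H](OC(C)(C)O3)[C@@H](O)[C@H]3[C@H]1C(C)=C
F8 | step 13 | 8,14-bis(tert-butyldimethylsilyl) ether of 20 | C=C[C@]1(CO[Si](C)(C)C(C)(C)C)C[C@H](O[Si](C)(C)C(C)(C)C)[C@@H](C(=C)C(=O)OC(C)(C)C)[C@H](O)[C@H]1C(C)=C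
F9 | step 13 | 8α,14-bis(tert-butyldimethylsilyloxy)elema-1,3,11(13)-trien-6α,12-olide | C=C[C@]1(CO[Si](C)(C)C(C)(C)C)C[C@H](O[Si](C)(C)C(C)(C)C)[C@H]2C(=C)C(=O)O[C@@H]2[C@H]1C(C)=C
F10 | step 13 | 8α,14-dihydroxyelema-1,3,11(13)-trien-6α,12-olide | C=C[C@]1(CO)C[C@H](O)[C@H]2C(=C)C(=O)O[C@@H]2[C@H]1C(C)=C
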